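## Structural features

The target (C30H52O2) is a trans-fused decalin (rings A and B, C1–C10 in drimane numbering) whose C9 carries, through the methylene C11, an all-E farnesyl chain (C12–C22, trisubstituted alkenes at C13, C17 and C21). Ring A holds an equatorial secondary alcohol at C3 (3β) next to the gem-dimethyl carbon C4; ring B holds a tertiary alcohol at C8 (8α-OH, 8β-CH3) next to the chain-bearing C9. Four of the five stereocentres are contiguous (C5–C10–C9–C8), two of them fully substituted (quaternary C10, carbinol C8), and the fifth, C3, lies across ring A, para to C10; the configuration is 3S,5R,8R,9R,10S. The fragile groups are the tertiary C8 alcohol, which dehydrates under acid and closes an 8,12-ether as soon as C12 carries a leaving group, and the 1,5-polyene, which excludes strong acid, hydrogenation and electrophilic oxidants late in the route. The real difficulty is absolute control of the quaternary C10 together with C5, then C8 and C9 during closure of ring B, and the union of the congested C9 region with the polyene without touching its alkenes. The key step exploits the pattern of ring A: oxygen at C3 in a 1,4-relation to C10 and the gem-dimethyl C4 next to the methine C5. This is the imprint of a [4+2] adduct of a 2-silyloxy diene (C1=C2–C3=C4, C4 dimethylated) and an α-methyl enal (C5=C10, formyl carbon C9, C6–C8 arm on C5).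

## Logic of the disconnections

17 ⇒ 16. No skeletal bond is cut; a phenylsulfonyl group is put back on C11. It makes C11 a carbanion site and can be removed reductively at the end. The demand is a C–S cleavage that leaves three isolated alkenes and two free alcohols untouched.

16 ⇒ 13 + 14. The C11–C12 bond is cut. This removes the whole polyene as a commercial C15 allylic bromide with both E alkenes in place, so no alkene geometry has to be made. It also avoids an electrophilic C12 on the ring fragment, which would be trapped by the C8 hydroxyl. The demand is C-alkylation of a hindered α-sulfonyl carbanion in the presence of two alkoxides.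

13 ⇒ 12. The C8–C9 bond is cut, opening ring B to a methyl ketone and an (E)-vinyl sulfone. The sulfone that later serves in 16 is here the radical acceptor. Two stereocentres (C8, C9) are traded for none. The demand is a reductive ketyl–alkene closure in which the oxygen at C8 and C11 end up trans and both equatorial.

12 ⇒ 11 ⇒ 10. No skeletal bond is cut. The C8 ketone is traced to a terminal alkene and the C3 carbinol to the ketone. The alkene is inert in every earlier step, so no protecting group is needed for C8. The demands are Markovnikov oxidation of one alkene in the presence of the vinyl sulfone, and α-face hydride delivery at C3.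

10 ⇒ 7 + 8. The C9=C11 bond is cut (olefination), and the C3 ketone is returned to its silyl enol ether. This gives the direct cycloadduct and a commercial phosphonate. The demand is E-selective olefination of a neopentyl-type aldehyde.

7 ⇒ 3 + 6. The C1–C10 and C4–C5 bonds are cut (key step); ring A and both of its ring-fusion stereocentres disappear, leaving two achiral, short fragments. The demand is a catalyst that selects one enal face and a diene that reacts at a fully substituted terminus. A dioxolane-masked ketone arm was considered for 6 and set aside: an acetal is a Lewis base and a latent oxocarbenium ion next to a cationic boron acid and a silyl enol ether, and it costs two more steps.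

6 ⇒ 4 + 5. The C5=C10 bond is cut (Wittig), giving two commercial compounds. The demand is E geometry, which later fixes the trans relation of C9 and C6.

3 ⇒ 2 ⇒ 1. The O–Si bond is cut, then the ketone is traced to a commercial allylic alcohol. Aminomethylation of the saturated methyl ketone followed by elimination was set aside because it is regiochemically unreliable at a ketone with a methine α-carbon.

## Other disconnections considered

Alternative 1: The cut is C8–C9 of ring B together with the C12–O bond of a lactone, leading back to the monocyclic keto enoate A2. In the forward step a divalent samarium reductant turns the C8 ketone of A2 into a ketyl that adds to C9 of the enoate; the alkoxide then closes onto the ester to give the trans-fused 8α,12-lactone A1.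
- In its favour: the ketone/acrylate closure is the best-established member of this reaction family, and the lactone ties up the C8 oxygen in a rigid intermediate that should be easy to purify.
- Against it: it does nothing for ring A, so A2 still needs absolute control of C5 and C10 and presupposes a step such as step 4. The ester carbon becomes C12, so the chain must be joined at C12–C13. That requires lactone reduction, masking of the C8 hydroxyl before C12 is activated, an iodide, a zinc reagent, a palladium-catalysed coupling with an alkenyl iodide partner needing a three-step branch of its own, and deprotection.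
- Comparison: structurally the two plans are nested, since step 8 closes the same bond with a sulfone in place of the ester. On the reliability of the ring-closing event and on the steric ease of the fragment union (C12 is one carbon further from C9 than C11), this alternative is the better. On step economy the chosen plan is clearly better: two steps and no protecting group from 13, against about six steps from A1.

Alternative 2: The cut is C9–C11 and C10–CH3 on the ring B enone A4. In the forward step a vinylcopper reagent adds to C9 of A4 and the resulting enolate is methylated at C10, giving A3 in one flask without closing a ring.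
- In its favour: two C–C bonds form in one operation. The C8 carbinol is present and silylated from the start, so it is never exposed; on this point the alternative is better than the chosen plan, which creates C8 late. The vinyl group would allow hydroboration and alkyl–alkenyl coupling at C12–C13 with no polyanion, which is at least the equal of step 9.
- Against it: ring A, with three of the five stereocentres and both fully substituted carbons C4 and C10, must be annulated afterwards onto a hindered ketone (quaternisation of C10, aldol closure, gem-dimethylation, trans-selective reduction at C5, C3 reduction). The facial selectivity of the conjugate addition rests on telling a silyloxy group from a methyl group on C8. Alkylation of copper-derived enolates is sluggish. A4 needs its own enantioselective synthesis.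
- Comparison: the stereocontrol is substrate-based where the chosen plan uses a catalyst on achiral partners, and the step count would be clearly higher.

Alternative 3: The cut is C5–C10 and C8–C9, leading back to the acyclic trienal A6. In the forward step the (E)-enal C9=C10 adds intramolecularly across the (5E,7Z)-diene C5=C6–C7=C8 to give the trans-octalin aldehyde A5.
- In its favour: both rings, two bonds and four stereocentres (C5, C8, C9, C10) arise in one step; in bonds and stereocentres per step it is better than the chosen plan. The diene geometry translates directly into 8α-oxygen and 8β-methyl.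
- Against it: the diene terminus C8 is fully substituted and carries its silyloxy group on the inside, so the reactive s-cis conformer is strained. The dienophile carbon C10 is β,β-disubstituted and must bond to C5 next to the quaternary C4. Trans fusion and facial sense depend on remote control from the C3 silyloxy group. A6 needs a preset C3 stereocentre and a geometrically pure (Z)-dienol ether. After cyclisation C6=C7 must be saturated and the chain built out from a neopentyl-type C11 aldehyde.
- Comparison: the alternative concentrates the risk in one thermally demanding step under substrate control; the chosen plan spreads it over a catalytic cycloaddition and a separate ring B closure. Overall the alternative is not shorter once A6 and the post-cyclisation steps are counted.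

Key step: step 4

Remarks on the chemistry:
- Drimane numbering is used throughout (C11 on C9; C12–C22 from the farnesyl unit).
- The C8 ketone is carried through the cycloaddition as a terminal alkene (but-3-enyl arm); the bonds formed, the ring closed and the carbon skeletons of diene, enal and adduct are unchanged.
- The sense of induction of the (R)-catalyst is assigned from the formyl C–H···O binding model for α-substituted enals; if the opposite face is exposed, the (S)-catalyst is used with no other change.

## Route

Step 1
Reactants: 1 4-methylpent-1-en-3-ol (racemic)
Product: 2 4-methylpent-1-en-3-one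
Conditions: Dess–Martin periodinane (1.1 equiv), CH2Cl2, 0 °C → rt; distilled, kept cold with a trace of BHT
Reagents that add atoms: none
Why: Dess–Martin oxidation of a secondary allylic alcohol under neutral conditions avoids conjugate addition to, or polymerisation of, the vinyl ketone; the racemic carbinol centre of 1 is erased.

Step 2
Reactants: 2 4-methylpent-1-en-3-one
Product: 3 4-methyl-3-(tert-butyldimethylsilyloxy)penta-1,3-diene
Conditions: TBSOTf (1.1 equiv), Et3N (1.5 equiv), Et2O, 0 °C → rt
Reagents that add atoms: tert-butyldimethylsilyl trifluoromethanesulfonate, CC(C)(C)[Si](C)(C)OS(=O)(=O)C(F)(F)F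
Why: Soft enolisation (silyl triflate with a tertiary amine): O-silylation and deprotonation at the isopropyl methine, the only enolisable position, give the cross-conjugated dienol silyl ether; amine conjugate addition to the silylated enone is reversible and should drain to 3.

Step 3
Reactants: 4 pent-4-enal; 5 2-(triphenylphosphoranylidene)propanal
Product: 6 (E)-2-methylhepta-2,6-dienal
Conditions: toluene, 90 °C
Reagents that add atoms: none
Why: Wittig olefination with a formyl-stabilised ylide is E-selective, and the ylide should not react on with the less electrophilic, α-branched enal 6.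

Step 4
Reactants: 3 4-methyl-3-(tert-butyldimethylsilyloxy)penta-1,3-diene; 6 (E)-2-methylhepta-2,6-dienal
Product: 7 (1S,6S)-6-(but-3-en-1-yl)-4-[(tert-butyldimethylsilyl)oxy]-1,5,5-trimethylcyclohex-3-ene-1-carbaldehyde
Conditions: (R)-3,3-diphenyl-1-(2-methylphenyl)tetrahydro-1H,3H-pyrrolo[1,2-c][1,3,2]oxazaborole (20 mol %), HN(SO2CF3)2 (16 mol %), 3 (2 equiv), CH2Cl2, −78 → −40 °C; Et3N quench
Reagents that add atoms: none
Why: The formyl oxygen of 6 binds the cationic boron centre (formyl C–H held against the ring oxygen), which lowers the LUMO of the s-trans enal and leaves one π-face open. The silyloxy group makes C4 of 3 the nucleophilic terminus, so C4 bonds to the β-carbon C5 and C1 to the α-carbon C10, placing the C3 oxygen para to C10; with a fully substituted C4 the [4+2] event should be strongly asynchronous, C4–C5 leading (Mukaiyama–Michael character). The closest known reaction type is the oxazaborolidinium-catalysed Diels–Alder reaction of α-methyl enals with 2-silyloxy dienes, and Lewis-acid cycloadditions of 2-silyloxy dienes with a dimethylated terminus are also established. Ring A closes by intermolecular [4+2] cycloaddition, suprafacial on both partners (in the stepwise limit a 6-membered closure of the C10 boron enolate onto C1 of the silyloxyallyl cation). C10 and C5 are set together: their absolute configuration by the catalyst, which must expose the C10 Si/C5 Re face of the enal, and their relative configuration (formyl trans to the C6 arm, methyl cis to it) by the E geometry of 6. No endo/exo question arises because the diene termini carry two hydrogens and two methyl groups. The step needs enantiofacial selectivity (catalyst), para regioselectivity (silyloxy group) and chemoselectivity for cycloaddition over Mukaiyama aldol addition at the formyl group and over an achiral silyl-triflimide background; the bulky TBS group, the low temperature and the deficit of HN(SO2CF3)2 relative to the oxazaborolidine should secure the latter, and the monosubstituted alkene of the arm is not nucleophilic enough to interfere.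

Step 5
Reactants: 7 (1S,6S)-6-(but-3-en-1-yl)-4-[(tert-butyldimethylsilyl)oxy]-1,5,5-trimethylcyclohex-3-ene-1-carbaldehyde; 8 diethyl [(phenylsulfonyl)methyl]phosphonate
Product: 10 (3R,4S)-3-(but-3-en-1-yl)-2,2,4-trimethyl-4-[(E)-2-(phenylsulfonyl)ethenyl]cyclohexan-1-one, via silyl enol ether vinyl sulfone 9 (not isolated)
Conditions: NaH (1.3 equiv), THF, 0 → 45 °C; then 1 M HCl (aq), rt
Reagents that add atoms: none
Why: Horner–Wadsworth–Emmons olefination of the non-enolisable aldehyde with the sulfonyl-stabilised phosphonate anion should give the (E)-vinyl sulfone; aqueous acid then hydrolyses the silyl enol ether to the C3 ketone. Neither stereocentre is α to a carbonyl group, so none can epimerise.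

Step 6
Reactants: 10 (3R,4S)-3-(but-3-en-1-yl)-2,2,4-trimethyl-4-[(E)-2-(phenylsulfonyl)ethenyl]cyclohexan-1-one
Product: 11 (1S,3R,4S)-3-(but-3-en-1-yl)-2,2,4-trimethyl-4-[(E)-2-(phenylsulfonyl)ethenyl]cyclohexan-1-ol
Conditions: NaBH4, CeCl3·7H2O, MeOH, −40 °C
Reagents that add atoms: none
Why: Luche reduction; in the chair with both large groups equatorial the axial 4β and 10β methyl groups block the β-face, so hydride should enter axially from the α-face and give the equatorial 3β (3S) alcohol, as in 4,4-dimethyl-3-oxo terpenoids. CeCl3 and low temperature suppress conjugate addition to the vinyl sulfone.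

Step 7
Reactants: 11 (1S,3R,4S)-3-(but-3-en-1-yl)-2,2,4-trimethyl-4-[(E)-2-(phenylsulfonyl)ethenyl]cyclohexan-1-ol
Product: 12 4-{(1R,3S,6S)-3-hydroxy-2,2,6-trimethyl-6-[(E)-2-(phenylsulfonyl)ethenyl]cyclohexyl}butan-2-one
Conditions: PdCl2 (10 mol %), CuCl (1 equiv, turned over by O2), O2 (1 atm), DMF/H2O 7:1, rt
Reagents that add atoms: water, O
Why: Tsuji–Wacker oxidation: Markovnikov hydroxypalladation of the monosubstituted alkene and β-hydride elimination give the methyl ketone; the electron-poor 1,2-disubstituted vinyl sulfone and the secondary alcohol should be inert to divalent palladium under these conditions.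

Step 8
Reactants: 12 4-{(1R,3S,6S)-3-hydroxy-2,2,6-trimethyl-6-[(E)-2-(phenylsulfonyl)ethenyl]cyclohexyl}butan-2-one
Product: 13 (3S,5R,8R,9R,10S)-11-(phenylsulfonyl)drimane-3β,8α-diol
Conditions: SmI2 (2.5 equiv), MeOH (10 equiv), THF, −78 → 0 °C (no HMPA)
Reagents that add atoms: none
Why: Electron transfer from divalent samarium gives the samarium-bound C8 ketyl, which adds 6-exo-trig to C9 of the vinyl sulfone; the α-sulfonyl radical is reduced and protonated by methanol (reductive carbonyl–alkene cyclisation, established for acrylates and vinyl sulfones). In the chair transition state built on the fixed ring A chair, the bulky O–Sm group and the C9=C11 bond should both sit pseudo-equatorial and anti to each other, with the C8 methyl pseudo-axial. This gives 8α-OH/8β-CH3 and 9β-CH2SO2Ph (9α-H). Without HMPA the alkyl phenyl sulfone of the product should not be cleaved.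

Step 9
Reactants: 13 (3S,5R,8R,9R,10S)-11-(phenylsulfonyl)drimane-3β,8α-diol; 14 (2E,6E)-farnesyl bromide
Product: 16 (3S,5R,8R,9R,10S)-11-(phenylsulfonyl)-11-[(2E,6E)-3,7,11-trimethyldodeca-2,6,10-trien-1-yl]drimane-3β,8α-diol as a mixture of C11 epimers, via trilithiated sulfone 15 (not isolated)
Conditions: n-BuLi (3.1 equiv), THF/DMPU 5:1, −78 → −20 °C; then 14 (1.2 equiv), −78 → 0 °C; aqueous work-up
Reagents that add atoms: none
Why: Deprotonation gives the dialkoxide α-sulfonyl carbanion; the carbanion is by far the most nucleophilic site and should displace the primary allylic bromide by SN2 (classical sulfone alkylation for joining prenyl units) without touching the alkene geometry of 14. The new C11 centre is removed in step 10.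

Step 10
Reactants: 16 (3S,5R,8R,9R,10S)-11-(phenylsulfonyl)-11-[(2E,6E)-3,7,11-trimethyldodeca-2,6,10-trien-1-yl]drimane-3β,8α-diol
Product: 17 (3S,5R,8R,9R,10S)-11-[(2E,6E)-3,7,11-trimethyldodeca-2,6,10-trien-1-yl]drimane-3β,8α-diol (CID57401582)
Conditions: Na/Hg (6 % Na, 6 equiv), Na2HPO4 (8 equiv), MeOH/THF 2:1, −20 °C → rt
Reagents that add atoms: none
Why: Reductive desulfonylation by electron transfer: C–S cleavage releases benzenesulfinate and a C11 radical/anion that is protonated by the buffered methanol; isolated trisubstituted alkenes and free alcohols are inert, and both C11 epimers of 16 converge on 17.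

## Compound list

1 | 4-methylpent-1-en-3-ol (racemic) | C=CC(O)C(C)C | starting material
2 | 4-methylpent-1-en-3-one | C=CC(=O)C(C)C | intermediate
3 | 4-methyl-3-(tert-butyldimethylsilyloxy)penta-1,3-diene | C=CC(O[Si](C)(C)C(C)(C)C)=C(C)C | intermediate
4 | pent-4-enal | C=CCCC=O | starting material
5 | 2-(triphenylphosphoranylidene)propanal | CC(C=O)=P(c1ccccc1)(c1ccccc1)c1ccccc1 | starting material
6 | (E)-2-methylhepta-2,6-dienal | O=C/C(C)=C/CCC=C | intermediate
7 | (1S,6S)-6-(but-3-en-1-yl)-4-[(tert-butyldimethylsilyl)oxy]-1,5,5-trimethylcyclohex-3-ene-1-carbaldehyde | O=C[C@@]1(C)CC=C(O[Si](C)(C)C(C)(C)C)C(C)(C)[C@@H]1CCC=C | intermediate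
8 | diethyl [(phenylsulfonyl)methyl]phosphonate | CCOP(=O)(CS(=O)(=O)c1ccccc1)OCC | starting material
9 | {[(4S,5R)-5-(but-3-en-1-yl)-4,6,6-trimethyl-4-[(E)-2-(phenylsulfonyl)ethenyl]cyclohex-1-en-1-yl]oxy}(tert-butyl)dimethylsilane | O=S(=O)(c1ccccc1)/C=C/[C@@]1(C)CC=C(O[Si](C)(C)C(C)(C)C)C(C)(C)[C@@H]1CCC=C | intermediate (not isolated)
10 | (3R,4S)-3-(but-3-en-1-yl)-2,2,4-trimethyl-4-[(E)-2-(phenylsulfonyl)ethenyl]cyclohexan-1-one | O=S(=O)(c1ccccc1)/C=C/[C@@]1(C)CCC(=O)C(C)(C)[C@@H]1CCC=C | intermediate
11 | (1S,3R,4S)-3-(but-3-en-1-yl)-2,2,4-trimethyl-4-[(E)-2-(phenylsulfonyl)ethenyl]cyclohexan-1-ol | O=S(=O)(c1ccccc1)/C=C/[C@@]1(C)CC[C@H](O)C(C)(C)[C@@H]1CCC=C | intermediate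
12 | 4-{(1R,3S,6S)-3-hydroxy-2,2,6-trimethyl-6-[(E)-2-(phenylsulfonyl)ethenyl]cyclohexyl}butan-2-one | O=S(=O)(c1ccccc1)/C=C/[C@@]1(C)CC[C@H](O)C(C)(C)[C@@H]1CCC(C)=O | intermediate
13 | (3S,5R,8R,9R,10S)-11-(phenylsulfonyl)drimane-3β,8α-diol | O=S(=O)(c1ccccc1)C[C@@H]1[C@@]2(C)CC[C@H](O)C(C)(C)[C@@H]2CC[C@@]1(C)O | intermediate
14 | (2E,6E)-farnesyl bromide | CC(C)=CCC/C(C)=C/CC/C(C)=C/CBr | starting material
15 | trilithium derivative of 13 (C3 and C8 alkoxides, C11 α-sulfonyl carbanion) | [Li]C(S(=O)(=O)c1ccccc1)[C@@H]1[C@@]2(C)CC[C@H](O[Li])C(C)(C)[C@@H]2CC[C@@]1(C)O[Li] | intermediate (not isolated)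
16 | (3S,5R,8R,9R,10S)-11-(phenylsulfonyl)-11-[(2E,6E)-3,7,11-trimethyldodeca-2,6,10-trien-1-yl]drimane-3β,8α-diol (C11 epimers) | CC(C)=CCC/C(C)=C/CC/C(C)=C/CC(S(=O)(=O)c1ccccc1)[C@@H]1[C@@]2(C)CC[C@H](O)C(C)(C)[C@@H]2CC[C@@]1(C)O | intermediate
17 | (3S,5R,8R,9R,10S)-11-[(2E,6E)-3,7,11-trimethyldodeca-2,6,10-trien-1-yl]drimane-3β,8α-diol (CID57401582) | CC(C)=CCC/C(C)=C/CC/C(C)=C/CC[C@@H]1[C@@]2(C)CC[C@H](O)C(C)(C)[C@@H]2CC[C@@]1(C)O | target

## Step count and least certain steps

Total: 10 steps. Longest linear sequence: 9 steps (1 → 2 → 3 → 7 → 10 → 11 → 12 → 13 → 16 → 17; steps 1, 2, 4–10). No protecting group is used apart from the silyl enol ether that the cycloaddition itself creates.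

Step 4 (key step). Most likely failure: cycloaddition at the fully substituted diene terminus is too slow under the chiral catalyst. That would leave room for protodesilylation of the diene, Mukaiyama aldol addition at the formyl group, and an achiral silyl-triflimide-catalysed background, giving low conversion or eroded enantiofacial selectivity.
Fallback (sets out from 3 and 6, returns at 11): the cycloaddition is run without a chiral catalyst under AlBr3/AlMe3 (mixed Lewis acid, toluene/CH2Cl2, about 0 °C), a known system for silyloxy dienes with fully substituted termini. This should give 7 as the racemate, that is 7 together with (1R,6R)-6-(but-3-en-1-yl)-4-[(tert-butyldimethylsilyl)oxy]-1,5,5-trimethylcyclohex-3-ene-1-carbaldehyde F1. Step 5 then gives racemic 10, that is 10 together with (3S,4R)-3-(but-3-en-1-yl)-2,2,4-trimethyl-4-[(E)-2-(phenylsulfonyl)ethenyl]cyclohexan-1-one F3, by way of the (4R,5S)-enantiomer of 9 F2. The absolute configuration is then introduced by a kinetic resolution in place of step 6: Corey–Bakshi–Shibata reduction with (R)-1-methyl-3,3-diphenyltetrahydro-1H,3H-pyrrolo[1,2-c][1,3,2]oxazaborole (20 mol %) and about 0.55 equiv of catecholborane in toluene at −78 °C. Catecholborane is chosen so that the terminal alkene is not hydroborated. For 10 the catalyst and the ring both direct hydride to the α-face (matched pair), so it should be reduced much faster, to 11. F3 is the mismatched partner and should remain largely as ketone; the part that reacts is expected to give mainly (1S,3S,4R)-3-(but-3-en-1-yl)-2,2,4-trimethyl-4-[(E)-2-(phenylsulfonyl)ethenyl]cyclohexan-1-ol F4, a diastereomer of 11 that can be removed by chromatography. 11 re-enters at step 7.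

Step 8. Most likely failure: electron transfer to the vinyl sulfone outruns ring closure (simple saturation or C–S cleavage), or closure goes through the other chair with the oxygen axial, losing control of C8.
Fallback (sets out from 12, returns at 13): 12 is treated with TBSOTf/Et3N to give the 3-O-TBS ether of 12 with the C8 ketone as its tert-butyldimethylsilyl enol ether F5 (terminal isomer shown; the internal isomer serves equally, since both give the same C8 radical). Fe(acac)3/PhSiH3 in EtOH/ethylene glycol at 60 °C transfers a hydrogen atom to the electron-rich enol ether. The neutral tertiary α-silyloxy radical at C8 closes 6-exo onto C9 of the vinyl sulfone, and the α-sulfonyl radical is reduced and protonated (hydrogen-atom-transfer reductive alkene coupling, known for silyl enol ether donors and vinyl sulfone acceptors). This should give the 3,8-bis-O-(tert-butyldimethylsilyl) ether of 13 F6, with the silyloxy group as the largest substituent on the radical carbon again pseudo-equatorial. HF·pyridine in THF then releases 13.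

Step 9. Most likely failure: incomplete C-alkylation, because the carbanion lies between the quaternary C8 and C10 and is part of a trilithiated aggregate; base-induced elimination of 14 would then compete.
Fallback (sets out from 13, returns at 16): both hydroxyls are masked first (TMSOTf, Et3N, CH2Cl2, −78 → 0 °C) to give the 3,8-bis-O-trimethylsilyl ether of 13 F7. A single equivalent of n-BuLi in THF/DMPU then generates a monolithiated, unaggregated α-sulfonyl carbanion, which is alkylated with 14 to the 3,8-bis-O-trimethylsilyl ether of 16 F8. Fluoride (Bu4NF, THF) returns 16 for step 10.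

Step 6. Most likely failure: poor facial selectivity in the conformationally mobile monocycle, or conjugate hydride addition to the vinyl sulfone.
Fallback (sets out from 10, returns at 11): reagent control in place of substrate control, by Corey–Bakshi–Shibata reduction with (R)-1-methyl-3,3-diphenyltetrahydro-1H,3H-pyrrolo[1,2-c][1,3,2]oxazaborole and catecholborane in toluene at −78 °C. The quaternary C4 is the large and the C2 methylene the small substituent, which should direct hydride to the α-face and give the 3S alcohol 11 directly; no new compound is involved.

## Further compounds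

F1 | step 4 | (1R,6R)-6-(but-3-en-1-yl)-4-[(tert-butyldimethylsilyl)oxy]-1,5,5-trimethylcyclohex-3-ene-1-carbaldehyde (enantiomer of 7) | O=C[C@]1(C)CC=C(O[Si](C)(C)C(C)(C)C)C(C)(C)[C@H]1CCC=C
F2 | step 4 | (4R,5S)-enantiomer of 9 | O=S(=O)(c1ccccc1)/C=C/[C@]1(C)CC=C(O[Si](C)(C)C(C)(C)C)C(C)(C)[C@H]1CCC=C
F3 | step 4 | (3S,4R)-3-(but-3-en-1-yl)-2,2,4-trimethyl-4-[(E)-2-(phenylsulfonyl)ethenyl]cyclohexan-1-one (enantiomer of 10) | O=S(=O)(c1ccccc1)/C=C/[C@]1(C)CCC(=O)C(C)(C)[C@H]1CCC=C
F4 | step 4 | (1S,3S,4R)-3-(but-3-en-1-yl)-2,2,4-trimethyl-4-[(E)-2-(phenylsulfonyl)ethenyl]cyclohexan-1-ol (diastereomer of 11) | O=S(=O)(c1ccccc1)/C=C/[C@]1(C)CC[C@H](O)C(C)(C)[C@H]1CCC=C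
F5 | step 8 | 3-O-TBS ether of 12 with the C8 ketone as its tert-butyldimethylsilyl enol ether (terminal isomer) | O=S(=O)(c1ccccc1)/C=C/[C@@]1(C)CC[C@H](O[Si](C)(C)C(C)(C)C)C(C)(C)[C@@H]1CCC(=C)O[Si](C)(C)C(C)(C)C
F6 | step 8 | 3,8-bis-O-(tert-butyldimethylsilyl) ether of 13 | O=S(=O)(c1ccccc1)C[C@@H]1[C@@]2(C)CC[C@H](O[Si](C)(C)C(C)(C)C)C(C)(C)[C@@H]2CC[C@@]1(C)O[Si](C)(C)C(C)(C)C
F7 | step 9 | 3,8-bis-O-trimethylsilyl ether of 13 | O=S(=O)(c1ccccc1)C[C@@H]1[C@@]2(C)CC[C@H](O[Si](C)(C)C)C(C)(C)[C@@H]2CC[C@@]1(C)O[Si](C)(C)C
F8 | step 9 | 3,8-bis-O-trimethylsilyl ether of 16 (C11 epimers) | CC(C)=CCC/C(C)=C/CC/C(C)=C/CC(S(=O)(=O)c1ccccc1)[C@@H]1[C@@]2(C)CC[C@H](O[Si](C)(C)C)C(C)(C)[C@@H]2CC[C@@]1(C)O[Si](C)(C)C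
F0 | step 6 | none | none
A1 | alternative 1 | 3β-(tert-butyldimethylsilyloxy)-13,14,15,16-tetranorlabdan-8α,12-olide (sclareolide type) | O=C1C[C@@H]2[C@@]3(C)CC[C@H](O[Si](C)(C)C(C)(C)C)C(C)(C)[C@@H]3CC[C@@]2(C)O1
A2 | alternative 1 | ethyl (E)-3-[ring A]-prop-2-enoate with 3β-silyloxy group, C10 methyl and 3-oxobutyl arm on C5 (monocyclic keto enoate) | CCOC(=O)/C=C/[C@@]1(C)CC[C@H](O[Si](C)(C)C(C)(C)C)C(C)(C)[C@@H]1CCC(C)=O
A3 | alternative 2 | 2-methyl-3-vinyl-4-methyl-4-(tert-butyldimethylsilyloxy)cyclohexanone (C5 ketone; C8 and C9 as in the target) | C=C[C@@H]1[C@@H](C)C(=O)CC[C@@]1(C)O[Si](C)(C)C(C)(C)C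
A4 | alternative 2 | (R)-4-methyl-4-(tert-butyldimethylsilyloxy)cyclohex-2-en-1-one | O=C1C=C[C@](C)(O[Si](C)(C)C(C)(C)C)CC1
A5 | alternative 3 | trans-fused octalin C11 aldehyde with C6=C7 alkene, 3β- and 8α-silyloxy groups | O=C[C@@H]1[C@@]2(C)CC[C@H](O[Si](C)(C)C(C)(C)C)C(C)(C)[C@@H]2C=C[C@@]1(C)O[Si](C)(C)C(C)(C)C
A6 | alternative 3 | (2E,8E,10Z)-6,11-bis(tert-butyldimethylsilyloxy)-3,7,7-trimethyldodeca-2,8,10-trienal, (6S) | O=C/C=C(\C)CC[C@H](O[Si](C)(C)C(C)(C)C)C(C)(C)/C=C/C=C(/C)O[Si](C)(C)C(C)(C)C
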